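**Plan**

- Retrosynthesis cuts the two para-disposed C(=O)–CH bonds of the quinone ring: C1–C6 and C4–C3, where C1 is the carbonyl next to the furyl-bearing C2. This leaves two O=C–C=C triads, C1–C2–C3 on the furan and C4–C5–C6 free, and each triad is a cyclopropenone opened at one C(=O)–C bond.
- The feature that allows this is that the 1,4-benzoquinone ring is the head-to-tail union of two such triads, so every new bond joins an acyl carbon to a vinyl carbon and the strain of two three-membered rings pays for both bonds.
- Further cuts: furan C5–cyclopropene bond (Negishi), ester C–O (Steglich), prenyl C=C (cross-metathesis), carbinol C–C (allylation), furan C5–I.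
- Forward: the furan ring is bought as furan-3-carbaldehyde. C5 is iodinated, the side chain is built, the three-membered ring is attached as its acetal and unmasked, and the quinone ring arises last by a nickel-mediated [3+3] union with cyclopropenone.
- Stereochemistry: the single (S) center comes from a Keck allylation with the (S)-BINOL–titanium catalyst; no later step breaks a bond at that carbon.

Key step: step 10

Remark: the facial sense of the (S)-BINOL–titanium catalyst is assumed to be the one established for benzaldehyde (Si-face attack). The priority order O > furyl > CH2 > H holds for every intermediate, so alcohol, ester and target all carry the descriptor (S).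

**Route**

Step 1
Reactants: 1 furan-3-carbaldehyde
Product: 5 5-iodofuran-3-carbaldehyde, via lithium α-morpholino alkoxide 2 (not isolated), via C5-lithiated alkoxide 3 (not isolated), via iodinated alkoxide 4 (not isolated)
Conditions: morpholine, n-BuLi, THF, −78 °C; then 1; s-BuLi, −78 °C; I2, −78 °C → rt; H2O work-up
Reagents that add atoms: iodine, II
Why: In situ protection of the aldehyde as its lithium α-amino alkoxide followed by directed lithiation should metalate the free α-position C5, remote from the bulky carbinolate, and iodinolysis with aqueous collapse of the hemiaminal returns the aldehyde (α-amino alkoxide directed metalation).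

Step 2
Reactants: 5 5-iodofuran-3-carbaldehyde
Product: 7 (S)-1-(5-iodofuran-3-yl)but-3-en-1-ol, via tributylstannyl ether 6 (not isolated)
Conditions: allylSnBu3, (S)-BINOL (20 mol %), Ti(OiPr)4 (10 mol %), 4 Å MS, CH2Cl2, −20 °C; aq. NaHCO3
Reagents that add atoms: allyltributylstannane, C=CC[Sn](CCCC)(CCCC)CCCC
Why: Keck asymmetric allylation, in which the (S)-BINOL–titanium Lewis acid binds the aldehyde and exposes its Si face to the allylstannane, should set the (S) carbinol center as it does for benzaldehyde.

Step 3
Reactants: 7 (S)-1-(5-iodofuran-3-yl)but-3-en-1-ol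
Product: 8 (S)-1-(5-iodofuran-3-yl)-4-methylpent-3-en-1-ol
Conditions: 2-methylbut-2-ene (large excess), second-generation Grubbs catalyst (3 mol %), CH2Cl2, 35 °C
Reagents that add atoms: 2-methylbut-2-ene, CC=C(C)C
Why: Olefin cross-metathesis of the terminal alkene with 2-methylbut-2-ene exchanges the methylidene for an isopropylidene terminus to give the prenyl group with release of propene, and the carbinol center is not involved.

Step 4
Reactants: 8 (S)-1-(5-iodofuran-3-yl)-4-methylpent-3-en-1-ol
Product: 9 (S)-1-(5-iodofuran-3-yl)-4-methylpent-3-en-1-yl 3-methylbut-2-enoate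
Conditions: 3-methylbut-2-enoic acid, DCC, DMAP (cat.), CH2Cl2, 0 °C → rt
Reagents that add atoms: 3-methylbut-2-enoic acid, CC(C)=CC(=O)O
Why: Steglich esterification acylates the secondary alcohol through the DCC-activated acid and its acylpyridinium, so the carbinol C–O bond is untouched and the (S) configuration is retained.

Step 5
Reactants: 10 1,3-dichloropropan-2-one
Product: 11 2,2-bis(chloromethyl)-5,5-dimethyl-1,3-dioxane
Conditions: 2,2-dimethylpropane-1,3-diol, TsOH·H2O (cat.), benzene, reflux, Dean–Stark
Reagents that add atoms: 2,2-dimethylpropane-1,3-diol, OCC(C)(C)CO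
Why: Acid-catalysed acetalisation with azeotropic removal of water drives the ketone to the six-membered dioxane.

Step 6
Reactants: 11 2,2-bis(chloromethyl)-5,5-dimethyl-1,3-dioxane
Product: 14 6,6-dimethyl-4,8-dioxaspiro[2.5]oct-1-ene, via chlorocyclopropane acetal 12 (not isolated), via sodium cyclopropenide 13 (not isolated)
Conditions: NaNH2 (3 equiv), liquid NH3, −50 → −35 °C; then NH4Cl
Reagents that add atoms: none
Why: α-Deprotonation of one CH2Cl and intramolecular displacement of the other chloride (1,3-elimination) closes the cyclopropane 12, 1,2-dehydrochlorination gives the cyclopropene, and the third equivalent of amide holds it as its sodium salt 13 until the NH4Cl quench.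

Step 7
Reactants: 14 6,6-dimethyl-4,8-dioxaspiro[2.5]oct-1-ene; 9 (S)-1-(5-iodofuran-3-yl)-4-methylpent-3-en-1-yl 3-methylbut-2-enoate
Product: 17 (S)-1-[5-(6,6-dimethyl-4,8-dioxaspiro[2.5]oct-1-en-1-yl)furan-3-yl]-4-methylpent-3-en-1-yl 3-methylbut-2-enoate, via lithiated acetal 15 (not isolated), via cyclopropenylzinc chloride 16 (not isolated)
Conditions: 14 (1.3 equiv), n-BuLi, THF, −78 °C; ZnCl2, −78 → 0 °C; then 9, Pd(PPh3)4 (5 mol %), THF, rt
Reagents that add atoms: none
Why: The acidic vinylic C–H of the cyclopropenone acetal is lithiated and transmetalated to zinc, and Negishi coupling of this alkenylzinc with the 2-iodofuran at Pd(PPh3)4 should form the furan–cyclopropene bond without touching the ester.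

Step 8
Reactants: 17 (S)-1-[5-(6,6-dimethyl-4,8-dioxaspiro[2.5]oct-1-en-1-yl)furan-3-yl]-4-methylpent-3-en-1-yl 3-methylbut-2-enoate
Product: 18 (S)-4-methyl-1-[5-(3-oxocycloprop-1-en-1-yl)furan-3-yl]pent-3-en-1-yl 3-methylbut-2-enoate
Conditions: Amberlyst-15, acetone/H2O, rt
Reagents that add atoms: water, O
Why: Acid-catalysed acetal hydrolysis on a sulfonic acid resin is mild enough for the ester and the prenyl alkene and is driven by the aromatic cyclopropenium-oxide character of the cyclopropenone that forms.

Step 9
Reactants: 14 6,6-dimethyl-4,8-dioxaspiro[2.5]oct-1-ene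
Product: 19 cycloprop-2-en-1-one
Conditions: Amberlyst-15, acetone/H2O, 0 °C → rt; filtration; bulb-to-bulb distillation; kept as a titrated toluene solution at −20 °C
Reagents that add atoms: water, O
Why: The same resin-catalysed acetal hydrolysis should release the parent cyclopropenone, which is kept cold and dilute to suppress polymerisation.

Step 10
Reactants: 18 (S)-4-methyl-1-[5-(3-oxocycloprop-1-en-1-yl)furan-3-yl]pent-3-en-1-yl 3-methylbut-2-enoate; 19 cycloprop-2-en-1-one
Product: 22 (S)-1-[5-(3,6-dioxocyclohexa-1,4-dien-1-yl)furan-3-yl]-4-methylpent-3-en-1-yl 3-methylbut-2-enoate, via nickelacyclobutenone 20 (not isolated), via nickelacycloheptadienedione 21 (not isolated)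
Conditions: Ni(cod)2 (1.05 equiv), THF, −40 °C, 18 added dropwise; then 19 (3 equiv), −40 °C → rt; air, aq. NH4Cl
Reagents that add atoms: none
Why: Proposed new method: zerovalent nickel should insert oxidatively into the less hindered C(=O)–CH bond of the three-membered ring of 18 to give nickelacyclobutenone 20, the strained C=C of 19 should then insert into the nickel–acyl bond and β-carbon elimination should open the second three-membered ring to the seven-membered nickelacycle 21, and acyl–vinyl reductive elimination closes the quinone, both ring openings being driven by release of cyclopropenone strain. The closest known reaction type is the cyclodimerisation of diarylcyclopropenones to tetraaryl-1,4-benzoquinones mediated by zerovalent nickel; the cross-union of a monosubstituted cyclopropenone with the parent one is new. The six-membered ring is closed as a formal [3+3] union of two C3O units, its last bond being made by reductive elimination from the seven-membered metallacycle. No stereocenter is formed, and the (S) acyloxy carbon is remote from the reacting atoms and is not touched. The step needs cross-union over homodimerisation and head-to-tail (para) over head-to-head (ortho) union: the first is secured by the order of addition (18 is added slowly to a full equivalent of nickel so that free 18 never meets its own nickelacycle, and only then is 19 admitted), the second by the matched polarity of acyl migration to the alkene, which makes each new bond an acyl–vinyl bond as in the known homodimerisation. Insertion of nickel into the other C(=O)–C bond of 18 would lead to the same quinone.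

**Compound list**

1 | furan-3-carbaldehyde | O=Cc1ccoc1 | starting material
2 | lithium (furan-3-yl)(morpholin-4-yl)methanolate | [Li]OC(N1CCOCC1)c1ccoc1 | intermediate
3 | lithium (5-lithiofuran-3-yl)(morpholin-4-yl)methanolate | [Li]OC(N1CCOCC1)c1coc([Li])c1 | intermediate
4 | lithium (5-iodofuran-3-yl)(morpholin-4-yl)methanolate | [Li]OC(N1CCOCC1)c1coc(I)c1 | intermediate
5 | 5-iodofuran-3-carbaldehyde | O=Cc1coc(I)c1 | intermediate
6 | tributyl{[(S)-1-(5-iodofuran-3-yl)but-3-en-1-yl]oxy}stannane | C=CC[C@H](O[Sn](CCCC)(CCCC)CCCC)c1coc(I)c1 | intermediate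
7 | (S)-1-(5-iodofuran-3-yl)but-3-en-1-ol | C=CC[C@H](O)c1coc(I)c1 | intermediate
8 | (S)-1-(5-iodofuran-3-yl)-4-methylpent-3-en-1-ol | CC(C)=CC[C@H](O)c1coc(I)c1 | intermediate
9 | (S)-1-(5-iodofuran-3-yl)-4-methylpent-3-en-1-yl 3-methylbut-2-enoate | CC(C)=CC[C@H](OC(=O)C=C(C)C)c1coc(I)c1 | intermediate
10 | 1,3-dichloropropan-2-one | ClCC(=O)CCl | starting material
11 | 2,2-bis(chloromethyl)-5,5-dimethyl-1,3-dioxane | ClCC1(CCl)OCC(C)(C)CO1 | intermediate
12 | 1-chloro-6,6-dimethyl-4,8-dioxaspiro[2.5]octane | ClC1CC12OCC(C)(C)CO2 | intermediate
13 | sodium 6,6-dimethyl-4,8-dioxaspiro[2.5]oct-1-en-1-ide | [Na]C1=CC12OCC(C)(C)CO2 | intermediate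
14 | 6,6-dimethyl-4,8-dioxaspiro[2.5]oct-1-ene | C1=CC12OCC(C)(C)CO2 | intermediate
15 | 1-lithio-6,6-dimethyl-4,8-dioxaspiro[2.5]oct-1-ene | [Li]C1=CC12OCC(C)(C)CO2 | intermediate
16 | chloro(6,6-dimethyl-4,8-dioxaspiro[2.5]oct-1-en-1-yl)zinc | Cl[Zn]C1=CC12OCC(C)(C)CO2 | intermediate
17 | (S)-1-[5-(6,6-dimethyl-4,8-dioxaspiro[2.5]oct-1-en-1-yl)furan-3-yl]-4-methylpent-3-en-1-yl 3-methylbut-2-enoate | CC(C)=CC[C@H](OC(=O)C=C(C)C)c1coc(C2=CC23OCC(C)(C)CO3)c1 | intermediate
18 | (S)-4-methyl-1-[5-(3-oxocycloprop-1-en-1-yl)furan-3-yl]pent-3-en-1-yl 3-methylbut-2-enoate | CC(C)=CC[C@H](OC(=O)C=C(C)C)c1coc(C2=CC2=O)c1 | intermediate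
19 | cycloprop-2-en-1-one | O=C1C=C1 | intermediate
20 | nickelacyclobutenone from 18: 1-nickelacyclobut-3-en-2-one carrying the furyl residue of 18 at C3 (cod on nickel not written) | CC(C)=CC[C@H](OC(=O)C=C(C)C)c1coc(C2=C[Ni]C2=O)c1 | intermediate
21 | nickelacycloheptadienedione: 1-nickelacyclohepta-3,6-diene-2,5-dione carrying the furyl residue of 18 at C6 (cod on nickel not written) | CC(C)=CC[C@H](OC(=O)C=C(C)C)c1coc(C2=C[Ni]C(=O)C=CC2=O)c1 | intermediate
22 | (S)-1-[5-(3,6-dioxocyclohexa-1,4-dien-1-yl)furan-3-yl]-4-methylpent-3-en-1-yl 3-methylbut-2-enoate | CC(C)=CC[C@H](OC(=O)C=C(C)C)c1coc(C2=CC(=O)C=CC2=O)c1 | target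

**Count and risks**

Total step count: 10. Longest linear sequence: 7 steps (steps 1, 2, 3, 4, 7, 8, 10, from furan-3-carbaldehyde).

Steps most likely to fail:

1. Step 10 (proposed method). Homodimerisation of either cyclopropenone, decarbonylation of nickelacycle 20 to an alkyne complex, head-to-head union to an ortho-quinone, or retention of the quinone on zerovalent nickel may each drain the cross-coupled product. The fallback uses known chemistry and buys the six-membered ring instead of building it. It sets out from iodide 9: Suzuki–Miyaura coupling with 2,5-dimethoxyphenylboronic acid (Pd(dppf)Cl2, K3PO4, dioxane/H2O, 60 °C) should give (S)-1-[5-(2,5-dimethoxyphenyl)furan-3-yl]-4-methylpent-3-en-1-yl 3-methylbut-2-enoate F1. Oxidative demethylation with (NH4)2Ce(NO3)6 in MeCN/H2O at 0 °C then comes back to the route at target 22.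

2. Step 8. Acid-promoted ionisation of the furylic C–O bond (loss of the ester or of configuration), hydration of the prenyl alkene, or hydrolytic ring opening and polymerisation of the cyclopropenone as it is unmasked may prevent isolation of 18. The fallback avoids both the acid step and the cyclopropenone. It sets out from iodide 9: stannylation with (Bu3Sn)2 and Pd(PPh3)4 in toluene at 90 °C should give (S)-4-methyl-1-[5-(tributylstannyl)furan-3-yl]pent-3-en-1-yl 3-methylbut-2-enoate F2. Stille coupling of this stannane with 2-bromo-1,4-benzoquinone (Pd(PPh3)4, CuI, dioxane, 70 °C) comes back to the route at target 22.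

3. Step 1. Metalation at C2 beside the carbinolate instead of at C5, or incomplete metalation, would give regioisomeric or unreacted aldehyde. The fallback replaces directed metalation by electrophilic aromatic substitution. It sets out from 1: iodination with N-iodosuccinimide and CF3CO2H in MeCN at rt should go to C5, because attack at C2 would place positive charge on the formyl-bearing carbon of the Wheland intermediate. It comes back to the route at 5 and makes no new compound (F0).

**Further compounds**

F1 | step 10 | (S)-1-[5-(2,5-dimethoxyphenyl)furan-3-yl]-4-methylpent-3-en-1-yl 3-methylbut-2-enoate | CC(C)=CC[C@H](OC(=O)C=C(C)C)c1coc(-c2cc(OC)ccc2OC)c1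
F2 | step 8 | (S)-4-methyl-1-[5-(tributylstannyl)furan-3-yl]pent-3-en-1-yl 3-methylbut-2-enoate | CC(C)=CC[C@H](OC(=O)C=C(C)C)c1coc([Sn](CCCC)(CCCC)CCCC)c1
F0 | step 1 | none | none
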